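**Retrosynthetic overview**

- The target is 8-(3,4-dimethoxyphenyl)-2,6-dimethoxynaphthalene-1,4-dione: ring A is the quinone ring (C1–C4, C4a, C8a), ring B the benzo ring (C4a, C5–C8, C8a) and ring C the aryl ring (C1'–C6') on C8. The route rests on the C8–C1' bond lying peri to the C1 oxygen and on the adjacent methoxy pair at C3'/C4', which is the oxygen pattern of 2,3-dimethoxybutadiene.
- Last disconnections: the quinone comes from a 1,2,4-trimethoxy ring A by oxidative demethylation, and aromatic ring C from its 1,4-cyclohexadiene by dehydrogenation.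
- Key disconnection: ring C is assembled on the naphthalene from a C8 ethynyl group (C1' and C6') and 2,3-dimethoxybuta-1,3-diene (C2'–C5') by a cobalt-catalysed [4+2], so no two finished arenes have to be joined at the peri position.
- Ring A comes from thermal ring expansion of a 4-aryl-4-hydroxy-3-methoxycyclobutenone, made from an ortho-(silylethynyl)aryllithium and 3-methoxycyclobutenedione. The latter is prepared from dimethyl squarate, because dimethyl squarate itself would leave a second methoxy group on C3.
- Order of ring formation: ring B is bought as the anisole, ring A closes in step 5, ring C closes in step 7 and becomes aromatic in step 8.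

Key step: step 7

Assumption: the aryllithium attacks 3-methoxycyclobutenedione at C2, the ketone carbonyl flanked by the methoxy-bearing carbon, and not at C1, the vinylogous ester carbonyl, as is general for 3-alkoxycyclobutenediones; this places the methoxy group on C2 of the naphthalene. Compounds 1 and 12 are taken as purchasable.

**Route**

Step 1
Reactants: 1 4-bromo-3-iodoanisole; 2 trimethylsilylacetylene
Product: 3 [(2-bromo-5-methoxyphenyl)ethynyl]trimethylsilane
Conditions: PdCl2(PPh3)2 (2 mol%), CuI (4 mol%), Et3N, THF, rt
Reagents that add atoms: none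
Why: Sonogashira coupling: zerovalent palladium inserts into the C–I bond far faster than into the C–Br bond at room temperature, so the alkyne is attached only at C3 and the bromide is kept for step 4.

Step 2
Reactants: 4 dimethyl squarate
Product: 5 4-hydroxy-2,3-dimethoxycyclobut-2-en-1-one (racemic)
Conditions: LiAlH(OtBu)3 (1.05 equiv), THF, –78 to –30 °C; then H2O
Reagents that add atoms: none
Why: Carbonyl 1,2-reduction with a bulky, mild aluminium hydride should stop after one hydride transfer because the alkoxide formed deactivates the remaining vinylogous ester carbonyl; the new carbinol stereocenter forms as a racemate without control and is erased in step 3.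

Step 3
Reactants: 5 4-hydroxy-2,3-dimethoxycyclobut-2-en-1-one
Product: 6 3-methoxycyclobut-3-ene-1,2-dione
Conditions: conc. HCl (cat.), CH2Cl2, rt; use promptly
Reagents that add atoms: water, O
Why: Acid-catalysed allylic ionization–hydrolysis: loss of the C4 hydroxyl as water gives a cyclobutenyl cation stabilized by the C2 methoxy group, water adds at C2 and methanol is expelled, which leaves the C3 methoxy group on the new enedione.

Step 4
Reactants: 3 [(2-bromo-5-methoxyphenyl)ethynyl]trimethylsilane; 6 3-methoxycyclobut-3-ene-1,2-dione
Product: 8 4-hydroxy-3-methoxy-4-{4-methoxy-2-[(trimethylsilyl)ethynyl]phenyl}cyclobut-2-en-1-one (racemic), via aryllithium 7 (not isolated)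
Conditions: n-BuLi (1.05 equiv), THF, –78 °C; cannulate into 6 (1.2 equiv), THF, –78 °C; aq. NH4Cl
Reagents that add atoms: none
Why: Bromine–lithium exchange followed by 1,2-addition of the aryllithium to the more electrophilic C2 ketone of 6 (C1 is a deactivated vinylogous ester carbonyl), run by inverse addition at –78 °C to avoid double addition; the carbinol stereocenter forms as a racemate and becomes the sp2 carbon C1 of the naphthalene in step 5.

Step 5
Reactants: 8 4-hydroxy-3-methoxy-4-{4-methoxy-2-[(trimethylsilyl)ethynyl]phenyl}cyclobut-2-en-1-one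
Product: 10 1,2,4,6-tetramethoxy-8-[(trimethylsilyl)ethynyl]naphthalene, via hydroquinone 9 (not isolated)
Conditions: degassed p-xylene, 138 °C, Ar; cool; then MeI (6 equiv), K2CO3 (5 equiv), acetone, 50 °C, Ar
Reagents that add atoms: iodomethane, CI
Why: Thermal ring expansion of a 4-aryl-4-hydroxycyclobutenone (conrotatory 4π ring opening with the hydroxyl turning outward to an aryl vinylketene, 6π electrocyclization onto the only free ortho carbon, enolization) puts the carbinol carbon at C1, the methoxy carbon at C2 and the ketene carbon at C4, and Williamson O-methylation under argon then caps both phenols before the hydroquinone can oxidize.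

Step 6
Reactants: 10 1,2,4,6-tetramethoxy-8-[(trimethylsilyl)ethynyl]naphthalene
Product: 11 8-ethynyl-1,2,4,6-tetramethoxynaphthalene
Conditions: K2CO3 (0.2 equiv), MeOH/THF, rt
Reagents that add atoms: none
Why: Base-catalysed protodesilylation (methanolysis of the C(sp)–Si bond through a pentacoordinate silicate), to which the aryl methyl ethers are inert.

Step 7
Reactants: 11 8-ethynyl-1,2,4,6-tetramethoxynaphthalene; 12 2,3-dimethoxybuta-1,3-diene
Product: 13 8-(4,5-dimethoxycyclohexa-1,4-dien-1-yl)-1,2,4,6-tetramethoxynaphthalene
Conditions: CoBr2(dppe) (10 mol%; dppe = 1,2-bis(diphenylphosphino)ethane), Zn powder (20 mol%), ZnI2 (20 mol%), diene in threefold excess, CH2Cl2, rt, Ar; filter through basic Al2O3, evaporate, use at once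
Reagents that add atoms: none
Why: Zinc reduces CoBr2(dppe) (divalent cobalt) to a monovalent cobalt–diphosphine species, made cationic by ZnI2, which binds the terminal alkyne and the s-cis diene, couples them oxidatively to a cobaltacycle and reductively eliminates the unconjugated 1,4-cyclohexadiene, creating C1'–C2' and C5'–C6'. The closest known reaction type is the cobalt-catalysed neutral Diels–Alder reaction of terminal aryl alkynes with 2-oxygenated or 2,3-disubstituted 1,3-dienes. Ring C is closed as a six-membered carbocycle by this intermolecular, metal-templated [4+2] annulation, and no stereocenter is formed. The step needs chemoselectivity for the cross-adduct over alkyne cyclotrimerization, which the chelating diphosphine and the threefold excess of diene 12 should secure, and it has no regiochemical issue because the two halves of diene 12 are equivalent. The linear ethynyl group holds its reacting carbons away from the C1 methoxy group, so the peri crowding arises only once ring C is closed; the acid-labile bis-enol ether is kept intact by basic filtration and immediate use, and the unconsumed diene is removed unchanged on evaporation.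

Step 8
Reactants: 13 8-(4,5-dimethoxycyclohexa-1,4-dien-1-yl)-1,2,4,6-tetramethoxynaphthalene
Product: 14 8-(3,4-dimethoxyphenyl)-1,2,4,6-tetramethoxynaphthalene
Conditions: DDQ (1.1 equiv), anhydrous benzene, rt
Reagents that add atoms: none
Why: Dehydrogenative aromatization with a quinone oxidant: DDQ abstracts hydride from a doubly allylic CH2 of the electron-rich 1,4-diene and the cation loses a proton, the gain of aromaticity making this far faster than any oxidation of the methoxynaphthalene when one equivalent is used without water.

Step 9
Reactants: 14 8-(3,4-dimethoxyphenyl)-1,2,4,6-tetramethoxynaphthalene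
Product: 15 8-(3,4-dimethoxyphenyl)-2,6-dimethoxynaphthalene-1,4-dione (target)
Conditions: (NH4)2Ce(NO3)6 (2.5 equiv), MeCN/H2O 2:1, 0 °C, short reaction time
Reagents that add atoms: water, O
Why: Oxidative demethylation with tetravalent cerium: single-electron oxidation of the most electron-rich ring (ring A, three methoxy groups, para-dioxygenated) gives a radical cation that water attacks at C1 and C4 with loss of two molecules of methanol, so the 2-methoxy-1,4-quinone should form while ring B and ring C, which lack a para-dioxygen pair, are oxidized more slowly.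

**Compound list**

1 | 4-bromo-3-iodoanisole (1-bromo-2-iodo-4-methoxybenzene) | COc1ccc(Br)c(I)c1 | starting material
2 | trimethylsilylacetylene | C#C[Si](C)(C)C | starting material
3 | [(2-bromo-5-methoxyphenyl)ethynyl]trimethylsilane | COc1ccc(Br)c(C#C[Si](C)(C)C)c1 | intermediate
4 | dimethyl squarate (3,4-dimethoxycyclobut-3-ene-1,2-dione) | COC1=C(OC)C(=O)C1=O | starting material
5 | 4-hydroxy-2,3-dimethoxycyclobut-2-en-1-one (racemic) | COC1=C(OC)C(=O)C1O | intermediate
6 | 3-methoxycyclobut-3-ene-1,2-dione | COC1=CC(=O)C1=O | intermediate
7 | {4-methoxy-2-[(trimethylsilyl)ethynyl]phenyl}lithium | [Li]c1ccc(OC)cc1C#C[Si](C)(C)C | intermediate (not isolated)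
8 | 4-hydroxy-3-methoxy-4-{4-methoxy-2-[(trimethylsilyl)ethynyl]phenyl}cyclobut-2-en-1-one (racemic) | COC1=CC(=O)C1(O)c1ccc(OC)cc1C#C[Si](C)(C)C | intermediate
9 | 2,6-dimethoxy-8-[(trimethylsilyl)ethynyl]naphthalene-1,4-diol | COc1cc(O)c2cc(OC)cc(C#C[Si](C)(C)C)c2c1O | intermediate (not isolated)
10 | 1,2,4,6-tetramethoxy-8-[(trimethylsilyl)ethynyl]naphthalene | COc1cc(OC)c2cc(OC)cc(C#C[Si](C)(C)C)c2c1OC | intermediate
11 | 8-ethynyl-1,2,4,6-tetramethoxynaphthalene | COc1cc(OC)c2cc(OC)cc(C#C)c2c1OC | intermediate
12 | 2,3-dimethoxybuta-1,3-diene | C=C(OC)C(OC)=C | starting material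
13 | 8-(4,5-dimethoxycyclohexa-1,4-dien-1-yl)-1,2,4,6-tetramethoxynaphthalene | COc1cc(OC)c2cc(OC)cc(C3=CCC(OC)=C(OC)C3)c2c1OC | intermediate
14 | 8-(3,4-dimethoxyphenyl)-1,2,4,6-tetramethoxynaphthalene | COc1cc(OC)c2cc(OC)cc(-c3ccc(OC)c(OC)c3)c2c1OC | intermediate
15 | 8-(3,4-dimethoxyphenyl)-2,6-dimethoxynaphthalene-1,4-dione (CNP0128574.0; no stereocenters) | COC1=CC(=O)c2cc(OC)cc(-c3ccc(OC)c(OC)c3)c2C1=O | target

**Step count**

Total: 9 steps. Longest linear sequence: 8 steps (from dimethyl squarate 4 through steps 2, 3, 4, 5, 6, 7, 8 and 9; the arm from 1 is 7 steps).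

**Steps most likely to fail**

Step 7. The cross [4+2] may lose to alkyne cyclotrimerization, alkyne binding may be slowed by the peri methoxy group, and the bis-enol ether may be hydrolysed on the Lewis-acidic zinc salts. The fallback forms the C8–C1' bond before ring A exists, so the peri crowding is created in an intramolecular electrocyclization. It sets out from 1: Suzuki–Miyaura coupling at the C–I bond with (3,4-dimethoxyphenyl)boronic acid (Pd(PPh3)4, Na2CO3, DME/H2O, 70 °C) should give 2-bromo-3',4',5-trimethoxy-1,1'-biphenyl F1. Bromine–lithium exchange with n-BuLi at –78 °C gives (3',4',5-trimethoxy-1,1'-biphenyl-2-yl)lithium F2, which is added to 6 to give 4-hydroxy-3-methoxy-4-(3',4',5-trimethoxy-1,1'-biphenyl-2-yl)cyclobut-2-en-1-one F3. Thermolysis in p-xylene at 138 °C should give 8-(3,4-dimethoxyphenyl)-2,6-dimethoxynaphthalene-1,4-diol F4, and oxidation with Ag2O returns to the route at the target 15.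

Step 5. Hydroquinone 9 may be lost before it is capped, either by air oxidation or by attack of the peri C1 oxygen on the neighbouring alkyne under the basic methylation conditions. The fallback caps the oxygen that becomes O1 before the naphthalene is formed. It sets out from 8: O-methylation of the tertiary alcohol (MeI, Ag2O, K2CO3, MeCN, rt) gives 3,4-dimethoxy-4-{4-methoxy-2-[(trimethylsilyl)ethynyl]phenyl}cyclobut-2-en-1-one F5. The same thermal ring expansion (p-xylene, 138 °C) then gives 3,4,7-trimethoxy-5-[(trimethylsilyl)ethynyl]naphthalen-1-ol F6, in which only the remote C4 hydroxyl is free and which should be far less air-sensitive. Methylation with MeI and K2CO3 in acetone returns to the route at 10.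

Step 9. The cerium oxidation may take the wrong course, by demethylation across the C1/C2 pair to an ortho-quinone or by oxidation of the electron-rich ring C. The fallback fixes the para relationship before any carbonyl is released. It sets out from 14: anodic oxidation in KOH/MeOH (Pt anode, undivided cell, 0 °C) should give the quinone bisketal 8-(3,4-dimethoxyphenyl)-1,1,2,4,4,6-hexamethoxy-1,4-dihydronaphthalene F7. Hydrolysis of both ketals with dilute aqueous HCl in acetone returns to the route at 15.

**Further compounds**

F1 | step 7 | 2-bromo-3',4',5-trimethoxy-1,1'-biphenyl | COc1ccc(Br)c(-c2ccc(OC)c(OC)c2)c1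
F2 | step 7 | (3',4',5-trimethoxy-1,1'-biphenyl-2-yl)lithium | [Li]c1ccc(OC)cc1-c1ccc(OC)c(OC)c1
F3 | step 7 | 4-hydroxy-3-methoxy-4-(3',4',5-trimethoxy-1,1'-biphenyl-2-yl)cyclobut-2-en-1-one (racemic) | COC1=CC(=O)C1(O)c1ccc(OC)cc1-c1ccc(OC)c(OC)c1
F4 | step 7 | 8-(3,4-dimethoxyphenyl)-2,6-dimethoxynaphthalene-1,4-diol | COc1cc(O)c2cc(OC)cc(-c3ccc(OC)c(OC)c3)c2c1O
F5 | step 5 | 3,4-dimethoxy-4-{4-methoxy-2-[(trimethylsilyl)ethynyl]phenyl}cyclobut-2-en-1-one (racemic) | COC1=CC(=O)C1(OC)c1ccc(OC)cc1C#C[Si](C)(C)C
F6 | step 5 | 3,4,7-trimethoxy-5-[(trimethylsilyl)ethynyl]naphthalen-1-ol | COc1cc(O)c2cc(OC)cc(C#C[Si](C)(C)C)c2c1OC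
F7 | step 9 | 8-(3,4-dimethoxyphenyl)-1,1,2,4,4,6-hexamethoxy-1,4-dihydronaphthalene | COC1=CC(OC)(OC)c2cc(OC)cc(-c3ccc(OC)c(OC)c3)c2C1(OC)OC
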